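**Plan**
1. Retrosynthesis: the three methoxymethyl ethers (O5, O7, O2') are cut last; then the C2–C1' bond between ring C and ring B, giving an 8-prenylchromone (rings A and C) and a ring-B arylboronic acid; then, in the pyran fused to ring B, the bond from the pyran oxygen to the aromatic carbon C4', followed by the C5'–alkenyl bond; ring C is cut back to a 3-prenylated 2,4,6-trihydroxyacetophenone.
2. Forward order: the pyran on ring B is closed first (fragment B, steps 1–6); ring C is then built on prenylated ring A (fragment A, steps 7–9); the fragments are joined at C2 (step 10) and the phenols released (step 11).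
3. Enabling feature: in ring B the pyran oxygen sits on C4', ortho to C5' (which carries the three-carbon arm) and para to C1'. With fluorine on C4' and bromine on C1', C4' is the one ring carbon that a cis-allylic tertiary alkoxide on the C5' arm can reach and substitute.
4. This one ring closure fixes the linear 6,7-fusion of the chromene (phenol-based chromene annulations of 2,4-dioxygenated rings tend to give the angular isomer), delivers the pyran with its cis double bond at the final oxidation level, tells the two ring-B oxygens apart, and keeps bromine as the handle for C1'.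
5. Stereochemistry: the only stereocentre, C2 (S), is set in step 10 by enantioface-selective aryl transfer from a chiral bisphosphine–rhodium catalyst to C2 of the chromone; base-free and mildly acidic conditions afterwards should keep it.

Key step: step 5

Remark: compounds 1, 4, 12 and 13 are taken as commercial; the hand of the bisphosphine in step 10 is assigned by analogy with the known sense of such ligands in the arylation of cyclic enones and would be confirmed on the first run (the antipode is equally available).

**Route**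

Step 1
Reactants: 1 2-bromo-5-fluorophenol
Product: 2 2-bromo-5-fluoro-4-iodophenol
Conditions: N-iodosuccinimide (1.05 equiv), TsOH (10 mol %), MeCN, 0 °C → rt
Reagents that add atoms: N-iodosuccinimide, O=C1CCC(=O)N1I
Why: Electrophilic aromatic iodination: the hydroxyl group directs to its para position C4, which is also ortho to fluorine and less hindered than C6 between OH and F, so a single iodide is expected.

Step 2
Reactants: 2 2-bromo-5-fluoro-4-iodophenol
Product: 3 1-bromo-4-fluoro-5-iodo-2-(methoxymethoxy)benzene
Conditions: MOMCl (1.3 equiv), i-Pr2NEt (1.5 equiv), CH2Cl2, 0 °C → rt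
Reagents that add atoms: chloromethyl methyl ether (MOMCl), COCCl
Why: O-Alkylation of the phenol with the chloromethyl ether (Williamson-type etherification) masks the acidic OH, which as a phenoxide would deactivate ring B in step 5, as an acetal that survives base, organolithium and hydrogenation conditions.

Step 3
Reactants: 3 1-bromo-4-fluoro-5-iodo-2-(methoxymethoxy)benzene; 4 2-methylbut-3-yn-2-ol
Product: 5 4-[5-bromo-2-fluoro-4-(methoxymethoxy)phenyl]-2-methylbut-3-yn-2-ol
Conditions: PdCl2(PPh3)2 (2 mol %), CuI (4 mol %), Et3N, THF, rt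
Reagents that add atoms: none
Why: Sonogashira coupling; oxidative addition of zerovalent palladium is much faster at C–I than at C–Br or C–F at room temperature, so only C5' of ring B is alkynylated.

Step 4
Reactants: 5 4-[5-bromo-2-fluoro-4-(methoxymethoxy)phenyl]-2-methylbut-3-yn-2-ol
Product: 6 (Z)-4-[5-bromo-2-fluoro-4-(methoxymethoxy)phenyl]-2-methylbut-3-en-2-ol
Conditions: H2 (1 atm), 5% Pd/CaCO3 poisoned with Pb(OAc)2 (Lindlar catalyst), quinoline, EtOAc, rt
Reagents that add atoms: none
Why: Lindlar semihydrogenation: syn delivery of H2 on the poisoned palladium surface gives the cis (Z) alkene, and the lead/quinoline poisoning should spare the alkene, the C–Br bond and the C–F bond.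

Step 5
Reactants: 6 (Z)-4-[5-bromo-2-fluoro-4-(methoxymethoxy)phenyl]-2-methylbut-3-en-2-ol
Product: 8 6-bromo-7-(methoxymethoxy)-2,2-dimethyl-2H-chromene, via potassium alkoxide 7 (not isolated)
Conditions: KN(SiMe3)2 (1.05 equiv), THF, −20 °C; then DMF, 60 °C
Reagents that add atoms: none
Why: The potassium alkoxide 7 adds through oxygen to C4' of ring B (the carbon that carries fluorine) to give a Meisenheimer σ-adduct whose charge rests on C1' (stabilised inductively by bromine), C3' and C5', and loss of fluoride restores the arene, so the aryl C–O bond of the pyran forms by addition–elimination (intramolecular SNAr). The closest known reaction type is the base-mediated cyclisation of 2-fluoroaryl alkanols to chromans and dihydrobenzofurans by displacement of a non-activated or weakly activated aryl fluoride. The pyran ring closes in a 6-exo-trig mode with respect to the attacked C4'=C3' π-bond, and the cis alkene from step 4 holds the alkoxide within bonding distance of C4', giving a high effective molarity. No stereocentre is formed. The step needs site selectivity (only C4' bears a nucleofuge and is in reach; C6' on the other side of the arm carries hydrogen), chemoselectivity over the C–Br bond (no metal is present and bromide is a poor nucleofuge in addition–elimination) and retention of the alkene geometry (the arm has no allylic hydrogen through which base could isomerise it). Using only 1.05 equiv of base, consumed at −20 °C in forming 7, should suppress dehydrohalogenation to arynes.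

Step 6
Reactants: 8 6-bromo-7-(methoxymethoxy)-2,2-dimethyl-2H-chromene
Product: 11 [7-(methoxymethoxy)-2,2-dimethyl-2H-chromen-6-yl]boronic acid, via aryllithium 9 (not isolated), via lithium triisopropoxyborate 10 (not isolated)
Conditions: n-BuLi (1.1 equiv), THF, −78 °C; B(OiPr)3 (1.5 equiv), −78 °C → rt; aq NH4Cl
Reagents that add atoms: triisopropyl borate, CC(C)OB(OC(C)C)OC(C)C; water, O
Why: Bromine–lithium exchange at −78 °C (faster than any attack on the chromene or the acetal, and assisted by the ortho OCH2OCH3 group) followed by electrophilic trapping with the borate and mild hydrolysis is the standard route from an aryl bromide to an arylboronic acid.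

Step 7
Reactants: 12 1-(2,4,6-trihydroxyphenyl)ethan-1-one; 13 1-bromo-3-methylbut-2-ene
Product: 14 1-[2,4,6-trihydroxy-3-(3-methylbut-2-en-1-yl)phenyl]ethan-1-one
Conditions: DBU (1.0 equiv), THF, 0 °C → rt
Reagents that add atoms: none
Why: C-Alkylation of the ambident phloroglucinol-type phenolate by the allylic bromide (SN2); the two free ring carbons of 12 are equivalent, so mono-C-prenylation gives one constitution, with the prenyl group between two hydroxyls.

Step 8
Reactants: 14 1-[2,4,6-trihydroxy-3-(3-methylbut-2-en-1-yl)phenyl]ethan-1-one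
Product: 15 1-[2-hydroxy-4,6-bis(methoxymethoxy)-3-(3-methylbut-2-en-1-yl)phenyl]ethan-1-one
Conditions: MOMCl (2.2 equiv), i-Pr2NEt (2.5 equiv), CH2Cl2, 0 °C
Reagents that add atoms: chloromethyl methyl ether (MOMCl), COCCl
Why: Chemoselective O-alkylation (acetal formation) of the two more accessible hydroxyls: the 4-OH (para to the acyl group, most acidic, not chelated) and the 6-OH (flanked only by H) should react, while the 2-OH, hindered by the neighbouring prenyl group and held in the hydrogen bond to the ketone, should stay free.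

Step 9
Reactants: 15 1-[2-hydroxy-4,6-bis(methoxymethoxy)-3-(3-methylbut-2-en-1-yl)phenyl]ethan-1-one
Product: 17 5,7-bis(methoxymethoxy)-8-(3-methylbut-2-en-1-yl)-4H-chromen-4-one, via enaminone 16 (not isolated)
Conditions: Me2NCH(OMe)2 (3 equiv), toluene, 90 °C; concentrate; toluene–AcOH 10:1, 70 °C
Reagents that add atoms: N,N-dimethylformamide dimethyl acetal, COC(OC)N(C)C
Why: Condensation of the methyl ketone with the amide acetal gives the enaminone 16, and acid-promoted 6-endo-trig oxa-Michael addition of the free 2-OH with loss of dimethylamine (enaminone route to chromones) closes ring C; because the ring oxygen is the hydroxyl next to the prenyl group, the prenyl group ends at C8.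

Step 10
Reactants: 17 5,7-bis(methoxymethoxy)-8-(3-methylbut-2-en-1-yl)-4H-chromen-4-one; 11 [7-(methoxymethoxy)-2,2-dimethyl-2H-chromen-6-yl]boronic acid
Product: 18 (2S)-5,7-bis(methoxymethoxy)-2-[7-(methoxymethoxy)-2,2-dimethyl-2H-chromen-6-yl]-8-(3-methylbut-2-en-1-yl)-2,3-dihydro-4H-chromen-4-one
Conditions: [Rh(OH)(cod)]2 (2.5 mol %), (S)-MeO-F12-BIPHEP [(S)-2,2'-bis[bis(3,4,5-trifluorophenyl)phosphino]-6,6'-dimethoxy-1,1'-biphenyl] (5.5 mol %), 11 (3 equiv), toluene–H2O 10:1, 50 °C
Reagents that add atoms: none
Why: Rhodium-catalysed asymmetric 1,4-addition of an arylboronic acid to a chromone (Hayashi–Miyaura reaction): transmetalation gives an aryl complex of monovalent rhodium whose enantiofacial insertion into the C2=C3 bond, dictated by the C2-symmetric electron-poor bisphosphine, sets C2 as S, and protonolysis of the rhodium enolate by water without added base avoids ring opening to the chalcone.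

Step 11
Reactants: 18 (2S)-5,7-bis(methoxymethoxy)-2-[7-(methoxymethoxy)-2,2-dimethyl-2H-chromen-6-yl]-8-(3-methylbut-2-en-1-yl)-2,3-dihydro-4H-chromen-4-one
Product: 19 (2S)-5,7-dihydroxy-2-(7-hydroxy-2,2-dimethyl-2H-chromen-6-yl)-8-(3-methylbut-2-en-1-yl)-2,3-dihydro-4H-chromen-4-one
Conditions: 3 M aq HCl–MeOH 1:5, 40 °C, short reaction time
Reagents that add atoms: none
Why: Acid-catalysed methanolysis of the three methoxymethyl acetals (transacetalisation to dimethoxymethane); dilute acid at 40 °C should leave the prenyl group, the chromene double bond and the C2 stereocentre (which epimerises mainly under base) untouched.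

**Compound list**
1 | 2-bromo-5-fluorophenol | Oc1cc(F)ccc1Br | starting material
2 | 2-bromo-5-fluoro-4-iodophenol | Oc1cc(F)c(I)cc1Br | intermediate
3 | 1-bromo-4-fluoro-5-iodo-2-(methoxymethoxy)benzene | COCOc1cc(F)c(I)cc1Br | intermediate
4 | 2-methylbut-3-yn-2-ol | CC(C)(O)C#C | starting material
5 | 4-[5-bromo-2-fluoro-4-(methoxymethoxy)phenyl]-2-methylbut-3-yn-2-ol | CC(C)(O)C#Cc1cc(Br)c(OCOC)cc1F | intermediate
6 | (Z)-4-[5-bromo-2-fluoro-4-(methoxymethoxy)phenyl]-2-methylbut-3-en-2-ol | CC(C)(O)/C=C\c1cc(Br)c(OCOC)cc1F | intermediate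
7 | potassium (Z)-4-[5-bromo-2-fluoro-4-(methoxymethoxy)phenyl]-2-methylbut-3-en-2-olate | CC(C)([O-])/C=C\c1cc(Br)c(OCOC)cc1F.[K+] | intermediate
8 | 6-bromo-7-(methoxymethoxy)-2,2-dimethyl-2H-chromene | CC1(C)C=Cc2cc(Br)c(OCOC)cc2O1 | intermediate
9 | [7-(methoxymethoxy)-2,2-dimethyl-2H-chromen-6-yl]lithium | [Li]c1cc2C=CC(C)(C)Oc2cc1OCOC | intermediate
10 | lithium triisopropoxy[7-(methoxymethoxy)-2,2-dimethyl-2H-chromen-6-yl]borate | CC(C)O[B-](OC(C)C)(OC(C)C)c1cc2C=CC(C)(C)Oc2cc1OCOC.[Li+] | intermediate
11 | [7-(methoxymethoxy)-2,2-dimethyl-2H-chromen-6-yl]boronic acid | OB(O)c1cc2C=CC(C)(C)Oc2cc1OCOC | intermediate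
12 | 1-(2,4,6-trihydroxyphenyl)ethan-1-one | CC(=O)c1c(O)cc(O)cc1O | starting material
13 | 1-bromo-3-methylbut-2-ene | CC(C)=CCBr | starting material
14 | 1-[2,4,6-trihydroxy-3-(3-methylbut-2-en-1-yl)phenyl]ethan-1-one | CC(=O)c1c(O)cc(O)c(CC=C(C)C)c1O | intermediate
15 | 1-[2-hydroxy-4,6-bis(methoxymethoxy)-3-(3-methylbut-2-en-1-yl)phenyl]ethan-1-one | CC(=O)c1c(O)c(CC=C(C)C)c(OCOC)cc1OCOC | intermediate
16 | (E)-3-(dimethylamino)-1-[2-hydroxy-4,6-bis(methoxymethoxy)-3-(3-methylbut-2-en-1-yl)phenyl]prop-2-en-1-one | CN(C)/C=C/C(=O)c1c(O)c(CC=C(C)C)c(OCOC)cc1OCOC | intermediate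
17 | 5,7-bis(methoxymethoxy)-8-(3-methylbut-2-en-1-yl)-4H-chromen-4-one | O=c1ccoc2c(CC=C(C)C)c(OCOC)cc(OCOC)c12 | intermediate
18 | (2S)-5,7-bis(methoxymethoxy)-2-[7-(methoxymethoxy)-2,2-dimethyl-2H-chromen-6-yl]-8-(3-methylbut-2-en-1-yl)-2,3-dihydro-4H-chromen-4-one | CC(C)=CCc1c(OCOC)cc(OCOC)c2c1O[C@H](c1cc3c(cc1OCOC)OC(C)(C)C=C3)CC2=O | intermediate
19 | (2S)-5,7-dihydroxy-2-(7-hydroxy-2,2-dimethyl-2H-chromen-6-yl)-8-(3-methylbut-2-en-1-yl)-2,3-dihydro-4H-chromen-4-one | CC(C)=CCc1c(O)cc(O)c2c1O[C@H](c1cc3c(cc1O)OC(C)(C)C=C3)CC2=O | target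

**Count**
Total steps: 11. Longest linear sequence: 8 steps (steps 1–6, then 10 and 11); fragment A (steps 7–9) is made in parallel.

**Steps most likely to fail**

Step 10. Transmetalation and insertion may be slow for the ortho-substituted, electron-rich boronic acid, so that protodeboronation wins, or the facial selectivity may be insufficient. The fallback replaces enantioselective arylation by an aldol union followed by resolution; it sets out from 8 and 15 and comes back at 18, and steps 6 and 10 are then not needed. Bromine–lithium exchange on 8 (n-BuLi, THF, −78 °C) and quenching with DMF should give 7-(methoxymethoxy)-2,2-dimethyl-2H-chromene-6-carbaldehyde F1. Claisen–Schmidt condensation of F1 with 15 (KOH, EtOH, rt) should give (E)-1-[2-hydroxy-4,6-bis(methoxymethoxy)-3-(3-methylbut-2-en-1-yl)phenyl]-3-[7-(methoxymethoxy)-2,2-dimethyl-2H-chromen-6-yl]prop-2-en-1-one F2. 6-endo oxa-Michael cyclisation (NaOAc, EtOH, reflux) should give racemic 5,7-bis(methoxymethoxy)-2-[7-(methoxymethoxy)-2,2-dimethyl-2H-chromen-6-yl]-8-(3-methylbut-2-en-1-yl)-2,3-dihydro-4H-chromen-4-one F3. Kinetic resolution by asymmetric transfer hydrogenation (RuCl(p-cymene)[TsDPEN] of the hand that reduces the (2R) ketone, HCO2H–Et3N, rt) should convert the unwanted enantiomer into (2R,4R)-5,7-bis(methoxymethoxy)-2-[7-(methoxymethoxy)-2,2-dimethyl-2H-chromen-6-yl]-8-(3-methylbut-2-en-1-yl)-3,4-dihydro-2H-chromen-4-ol F4, from which the unreacted (2S) ketone 18 is separated by chromatography.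

Step 5. The addition step may be too slow on the weakly activated fluoroarene, so that dehydrohalogenation or decomposition of the alkoxide competes. The fallback raises the activation with a para-formyl group; it sets out from 6 and comes back at 18. Treatment of 6 with n-BuLi (2.1 equiv, THF, −78 °C; O–H deprotonation, then bromine–lithium exchange) and DMF should give 4-fluoro-5-[(Z)-3-hydroxy-3-methylbut-1-en-1-yl]-2-(methoxymethoxy)benzaldehyde F5, in which the formyl group is para to fluorine. KOtBu (THF, 0 °C → rt) should then close the pyran by the same addition–elimination, now strongly activated, to give 7-(methoxymethoxy)-2,2-dimethyl-2H-chromene-6-carbaldehyde F1, which is carried to 18 by the aldol and resolution sequence described for step 10.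

Step 8. The two ortho hydroxyls may be poorly discriminated, so that the acetal lands on the hydroxyl next to the prenyl group and the 6-prenyl series results. The fallback brings the prenyl group in after ring C by sigmatropic rearrangement; it sets out from 12 and 13, comes back at 17 and replaces steps 7–9. Compound 12 is cyclised (HC(OEt)3, HClO4; then hot water) to 5,7-dihydroxy-4H-chromen-4-one F6. The non-chelated 7-OH is protected selectively (MOMCl, i-Pr2NEt, CH2Cl2) to give 5-hydroxy-7-(methoxymethoxy)-4H-chromen-4-one F7. The chelated 5-OH is alkylated with 13 (K2CO3, DMF) to give 7-(methoxymethoxy)-5-[(3-methylbut-2-en-1-yl)oxy]-4H-chromen-4-one F8. Heating (N,N-diethylaniline, 190 °C) should trigger the para-Claisen–Cope sequence (3,3-shift to C6, then 3,3-shift to C8, which is para to O5) to give 5-hydroxy-7-(methoxymethoxy)-8-(3-methylbut-2-en-1-yl)-4H-chromen-4-one F9. MOMCl and NaH (THF) then give 17.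

**Further compounds**
F1 | step 10 | 7-(methoxymethoxy)-2,2-dimethyl-2H-chromene-6-carbaldehyde | CC1(C)C=Cc2cc(C=O)c(OCOC)cc2O1
F2 | step 10 | (E)-1-[2-hydroxy-4,6-bis(methoxymethoxy)-3-(3-methylbut-2-en-1-yl)phenyl]-3-[7-(methoxymethoxy)-2,2-dimethyl-2H-chromen-6-yl]prop-2-en-1-one | CC(C)=CCc1c(OCOC)cc(OCOC)c(C(=O)/C=C/c2cc3C=CC(C)(C)Oc3cc2OCOC)c1O
F3 | step 10 | racemic 5,7-bis(methoxymethoxy)-2-[7-(methoxymethoxy)-2,2-dimethyl-2H-chromen-6-yl]-8-(3-methylbut-2-en-1-yl)-2,3-dihydro-4H-chromen-4-one | CC(C)=CCc1c(OCOC)cc(OCOC)c2c1OC(c1cc3c(cc1OCOC)OC(C)(C)C=C3)CC2=O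
F4 | step 10 | (2R,4R)-5,7-bis(methoxymethoxy)-2-[7-(methoxymethoxy)-2,2-dimethyl-2H-chromen-6-yl]-8-(3-methylbut-2-en-1-yl)-3,4-dihydro-2H-chromen-4-ol | CC(C)=CCc1c(OCOC)cc(OCOC)c2c1O[C@@H](c1cc3c(cc1OCOC)OC(C)(C)C=C3)C[C@H]2O
F5 | step 5 | 4-fluoro-5-[(Z)-3-hydroxy-3-methylbut-1-en-1-yl]-2-(methoxymethoxy)benzaldehyde | CC(C)(O)/C=C\c1cc(C=O)c(OCOC)cc1F
F6 | step 8 | 5,7-dihydroxy-4H-chromen-4-one | O=c1ccoc2cc(O)cc(O)c12
F7 | step 8 | 5-hydroxy-7-(methoxymethoxy)-4H-chromen-4-one | O=c1ccoc2cc(OCOC)cc(O)c12
F8 | step 8 | 7-(methoxymethoxy)-5-[(3-methylbut-2-en-1-yl)oxy]-4H-chromen-4-one | O=c1ccoc2cc(OCOC)cc(OCC=C(C)C)c12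
F9 | step 8 | 5-hydroxy-7-(methoxymethoxy)-8-(3-methylbut-2-en-1-yl)-4H-chromen-4-one | O=c1ccoc2c(CC=C(C)C)c(OCOC)cc(O)c12
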